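**Retrosynthetic overview**

1. Target 23 is cut at the two ring–alkyne bonds (Sonogashira), giving enol triflate 4 (ring A, the monohydroxy end, primed positions), enol triflate 12 (ring B, the diol end, unprimed positions) and a linear C22 polyenediyne chain.
2. The chain comes from C10 dial 16 and two copies of C6 enyne ylide 18 (Wittig at C11′=C12′ and C11=C12), assembled in the order Wittig, Sonogashira (ring A), Wittig, Sonogashira (ring B).
3. Ring A: triflate 4 ⇐ cyclohexanone 3 ⇐ cyclopentanone 2 ⇐ cyclobutanone 1, by two successive one-carbon ring expansions (4→5 with CMe2 as an enantioselective desymmetrisation, then 5→6 with CHMe).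
4. Ring B: triflate 12 ⇐ cyclohexanone 10 ⇐ 9 ⇐ meso cyclopentanone 8 (from cyclopent-3-en-1-ol 5), by an enantioselective desymmetrising 5→6 ring expansion with CMe2 that fixes the cis-3,4-diol configuration.
5. Ring order: the six-membered ring A is completed first (steps 1–2), the six-membered ring B second (step 6); neither ring is made by cyclisation and both are joined to the chain last.

Assumption: the sense of induction of the new scandium-catalysed step cannot be predicted, so the antipode of ligand L that gives the drawn enantiomer is fixed in a pilot run for steps 1 and 6 (L is the C2-symmetric N,N′-dioxide diamide from one enantiomer of pipecolic acid and 2,6-diisopropylaniline with a (CH2)3 bridge; ent-L comes from the other enantiomer). Diazoethane and 2-diazopropane are used as freshly made cold ether solutions (from N-ethyl-N-nitrosourea/KOH and from acetone hydrazone/HgO/KOH).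

**Route**

Step 1
Reactants: 1 3-[(tert-butyldimethylsilyl)oxy]cyclobutan-1-one
Product: 2 (4S)-4-[(tert-butyldimethylsilyl)oxy]-2,2-dimethylcyclopentan-1-one
Conditions: Sc(OTf)3 (10 mol %), ligand L (12 mol %, of the enantiomeric series that gives 2), 2-diazopropane (1.5 equiv, Et2O, slow addition), 4 Å MS, CH2Cl2, −78 °C
Reagents that add atoms: 2-diazopropane, CC(C)=[N+]=[N-]
Why: Proposed new method: a chiral trivalent-scandium Lewis acid activates the prochiral cyclobutanone, the symmetrical non-stabilised diazoalkane adds to C=O to give a diazonium betaine whose two ring CH2 groups are enantiotopic, and the ligand pocket fixes the rotamer about the new C–C bond so that only one CH2 lies antiperiplanar to N2 and undergoes the strain-releasing 1,2-shift (Tiffeneau–Demjanov-type diazoalkane ring expansion), which sets the silyloxy-bearing centre as S while the inserted CMe2 carbon carries no stereocentre; the closest known reaction types are scandium-catalysed diazoalkane–ketone homologation with aryl- or ester-substituted diazo compounds and the catalytic enantioselective desymmetrising Baeyer–Villiger oxidation of 3-substituted cyclobutanones, where the same choice between enantiotopic migrating carbons is made in the Criegee adduct.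

Step 2
Reactants: 2 (4S)-4-[(tert-butyldimethylsilyl)oxy]-2,2-dimethylcyclopentan-1-one
Product: 3 (4R)-4-[(tert-butyldimethylsilyl)oxy]-2,2,6-trimethylcyclohexan-1-one (C6 epimer mixture)
Conditions: diazoethane (2 equiv, Et2O), AlMe3 (1.2 equiv), CH2Cl2, −78 → −40 °C
Reagents that add atoms: diazoethane, CC=[N+]=[N-]
Why: Organoaluminium-promoted diazoalkane homologation (Tiffeneau–Demjanov-type 1,2-shift ring expansion) in which the unhindered CH2 carbon, not the quaternary CMe2 carbon, migrates with loss of N2, so the C–O stereocentre is untouched (S becomes R only through a CIP priority change) and the new CHMe centre is left uncontrolled because it becomes sp2 in step 3.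

Step 3
Reactants: 3 (4R)-4-[(tert-butyldimethylsilyl)oxy]-2,2,6-trimethylcyclohexan-1-one
Product: 4 (4R)-4-[(tert-butyldimethylsilyl)oxy]-2,6,6-trimethylcyclohex-1-en-1-yl trifluoromethanesulfonate
Conditions: LiN(i-Pr)2 (1.2 equiv), THF, −78 → 0 °C; then PhNTf2 (1.3 equiv), 0 °C → rt
Reagents that add atoms: N-phenylbis(trifluoromethanesulfonimide), O=S(=O)(N(c1ccccc1)S(=O)(=O)C(F)(F)F)C(F)(F)F
Why: Enol triflate formation in which C6 is the only enolisable position, so the tetrasubstituted enolate forms regiospecifically and is sulfonylated on oxygen, erasing the uncontrolled C6 centre and leaving the silyloxy stereocentre (R) untouched.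

Step 4
Reactants: 5 cyclopent-3-en-1-ol
Product: 7 (3aR,6aS)-2,2-dimethyltetrahydro-4H-cyclopenta[d][1,3]dioxol-5-ol (C5 epimer mixture), via cyclopentane-1,2,4-triol 6 (not isolated)
Conditions: K2OsO4·2H2O (1 mol %), N-methylmorpholine N-oxide (1.3 equiv), acetone/H2O 8:1, rt; evaporate; then 2,2-dimethoxypropane (5 equiv), TsOH·H2O (5 mol %), acetone, rt
Reagents that add atoms: N-methylmorpholine N-oxide, C[N+]1([O-])CCOCC1; water, O; 2,2-dimethoxypropane, COC(C)(C)OC
Why: Upjohn dihydroxylation is a suprafacial syn addition and therefore gives the cis-1,2-diol, which alone can close the five-membered acetonide under acid catalysis, leaving the remote secondary alcohol free (its configuration does not matter because it is oxidised in step 5).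

Step 5
Reactants: 7 (3aR,6aS)-2,2-dimethyltetrahydro-4H-cyclopenta[d][1,3]dioxol-5-ol
Product: 8 (3aR,6aS)-2,2-dimethyltetrahydro-4H-cyclopenta[d][1,3]dioxol-5-one (meso)
Conditions: TEMPO (5 mol %), KBr (10 mol %), NaOCl (1.2 equiv), NaHCO3, CH2Cl2/H2O, 0 °C
Reagents that add atoms: none
Why: Anelli (TEMPO/hypochlorite) oxidation of the secondary alcohol at buffered pH leaves the acetonide intact and gives the meso ketone in which the two ring-fusion centres are fixed cis.

Step 6
Reactants: 8 (3aR,6aS)-2,2-dimethyltetrahydro-4H-cyclopenta[d][1,3]dioxol-5-one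
Product: 9 (4S,5R)-4,5-(isopropylidenedioxy)-2,2-dimethylcyclohexan-1-one
Conditions: Sc(OTf)3 (10 mol %), ligand L or ent-L (12 mol %), 2-diazopropane (2 equiv, Et2O, slow addition), 4 Å MS, CH2Cl2, −78 → −40 °C
Reagents that add atoms: 2-diazopropane, CC(C)=[N+]=[N-]
Why: Proposed new method: the same chiral Sc(OTf)3/N,N′-dioxide-catalysed insertion of 2-diazopropane, now on a meso cyclopentanone, in which the ligand pocket decides which of the two enantiotopic α-CH2 groups of the diazonium betaine lies antiperiplanar to N2 and migrates (Tiffeneau–Demjanov-type 1,2-shift), so that the six-membered ring with CMe2 next to C=O is formed and the pre-existing cis-diol centres become 4S,5R; the closest known reaction types are scandium-catalysed diazoalkane–cycloalkanone homologation with aryl or stabilised diazo compounds and the catalytic enantioselective desymmetrising Baeyer–Villiger oxidation of prochiral and meso cyclic ketones, and neither a dialkyldiazomethane nor a meso cyclopentanone has been used in such a desymmetrisation.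

Step 7
Reactants: 9 (4S,5R)-4,5-(isopropylidenedioxy)-2,2-dimethylcyclohexan-1-one
Product: 10 (4S,5R)-4,5-(isopropylidenedioxy)-2,2,6-trimethylcyclohexan-1-one (C6 epimer mixture)
Conditions: LiN(i-Pr)2 (1.05 equiv), THF, −78 °C; then MeI (3 equiv), −78 → −40 °C
Reagents that add atoms: iodomethane, CI
Why: Kinetic lithium enolate alkylation at the single enolisable CH2 (the other α-carbon is quaternary), run at −78 °C so that methylation outpaces E1cB loss of the β-acetonide oxygen, with the new methyl-bearing centre left as a mixture because it becomes sp2 in step 8.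

Step 8
Reactants: 10 (4S,5R)-4,5-(isopropylidenedioxy)-2,2,6-trimethylcyclohexan-1-one
Product: 11 (3aR,7aS)-2,2,4,6,6-pentamethyl-3a,6,7,7a-tetrahydro-1,3-benzodioxol-5-yl trifluoromethanesulfonate
Conditions: KN(SiMe3)2 (1.2 equiv), THF, −78 °C; then Comins' reagent (1.3 equiv), −78 → −40 °C
Reagents that add atoms: N-(5-chloropyridin-2-yl)bis(trifluoromethanesulfonimide), O=S(=O)(N(c1ccc(Cl)cn1)S(=O)(=O)C(F)(F)F)C(F)(F)F
Why: Enol triflate formation in which the base removes the only α-hydrogen to give the tetrasubstituted potassium enolate, which is trapped on oxygen at −78 °C before β-alkoxide elimination can compete, the two acetonide stereocentres being untouched.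

Step 9
Reactants: 11 (3aR,7aS)-2,2,4,6,6-pentamethyl-3a,6,7,7a-tetrahydro-1,3-benzodioxol-5-yl trifluoromethanesulfonate
Product: 12 (3R,4S)-3,4-dihydroxy-2,6,6-trimethylcyclohex-1-en-1-yl trifluoromethanesulfonate
Conditions: TFA/H2O/THF 2:1:4, 0 °C → rt
Reagents that add atoms: none
Why: Acid-catalysed acetal hydrolysis releases the cis-diol with retention at both C–O bonds, ionisation of the allylic C–O bond being disfavoured by the electron-poor vinyl triflate, and doing it here means the acid-labile polyene never meets acid.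

Step 10
Reactants: 13 fumaraldehyde bis(dimethyl acetal), 14 ethyl prop-1-enyl ether (2.2 equiv)
Product: 16 (2E,4E,6E)-2,7-dimethylocta-2,4,6-trienedial, via hexaalkoxy adduct 15 (not isolated)
Conditions: ZnCl2 (5 mol %), EtOAc, 0 → 25 °C; then AcOH/H2O/NaOAc, 95 °C; crystallise
Reagents that add atoms: water, O
Why: Müller–Cunradi–Pieroh (Mukaiyama-type) enol ether condensation at both acetal ends, followed by acidic hydrolysis and loss of methanol, gives the conjugated dial, whose all-E geometry is the thermodynamic one and is secured by crystallisation.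

Step 11
Reactants: 17 (E)-3-methylpent-2-en-4-yn-1-ol
Product: 18 [(2E)-3-methylpent-2-en-4-yn-1-yl]triphenylphosphonium bromide
Conditions: PPh3·HBr (1.05 equiv), CH2Cl2, 0 °C → rt; precipitate with Et2O
Reagents that add atoms: triphenylphosphine hydrobromide, Br.P(c1ccccc1)(c1ccccc1)c1ccccc1
Why: SN2-type substitution of the protonated primary allylic alcohol by triphenylphosphine (phosphonium salt formation) keeps the E geometry of the trisubstituted alkene, which later becomes the 9E and 9′E bonds.

Step 12
Reactants: 16 (2E,4E,6E)-2,7-dimethylocta-2,4,6-trienedial (2.0 equiv), 18 [(2E)-3-methylpent-2-en-4-yn-1-yl]triphenylphosphonium bromide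
Product: 19 (2E,4E,6E,8E,10E)-2,7,11-trimethyltrideca-2,4,6,8,10-pentaen-12-ynal
Conditions: NaOMe (1.1 equiv), MeOH/CH2Cl2, −10 °C → rt, salt added slowly to the dial; then heptane, 80 °C, 2 h, dark
Reagents that add atoms: none
Why: Wittig olefination with a semistabilised allylic ylide forms the C11′=C12′ bond, mono-olefination being ensured by the excess of 16 and by the lower electrophilicity of the vinylogous aldehyde in 19, and the hindered Z isomer of the new bond relaxes to E on gentle heating.

Step 13
Reactants: 19 (2E,4E,6E,8E,10E)-2,7,11-trimethyltrideca-2,4,6,8,10-pentaen-12-ynal, 4 (4R)-4-[(tert-butyldimethylsilyl)oxy]-2,6,6-trimethylcyclohex-1-en-1-yl trifluoromethanesulfonate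
Product: 20 (2E,4E,6E,8E,10E)-13-[(4R)-4-[(tert-butyldimethylsilyl)oxy]-2,6,6-trimethylcyclohex-1-en-1-yl]-2,7,11-trimethyltrideca-2,4,6,8,10-pentaen-12-ynal
Conditions: Pd(PPh3)4 (5 mol %), CuI (10 mol %), Et3N (3 equiv), DMF, rt, Ar, dark
Reagents that add atoms: none
Why: Sonogashira coupling, in which oxidative addition of zerovalent palladium into the vinyl C–OTf bond and transmetalation from the copper acetylide form the C6′–C7′ bond under conditions that leave the aldehyde, polyene, silyl ether and stereocentre untouched.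

Step 14
Reactants: 20 the C25 aldehyde of step 13, 18 [(2E)-3-methylpent-2-en-4-yn-1-yl]triphenylphosphonium bromide (1.5 equiv)
Product: 21 tert-butyldimethyl{[(1R)-3,5,5-trimethyl-4-[(3E,5E,7E,9E,11E,13E,15E)-3,7,12,16-tetramethyloctadeca-3,5,7,9,11,13,15-heptaene-1,17-diyn-1-yl]cyclohex-3-en-1-yl]oxy}silane
Conditions: NaOMe (1.6 equiv), MeOH/CH2Cl2, 0 °C → rt; then heptane, 80 °C, 2 h, dark
Reagents that add atoms: none
Why: Second Wittig olefination of the polyenal with the same ylide builds the C11=C12 bond (E after thermal relaxation of the hindered Z isomer) and brings in the second terminal alkyne with its E trisubstituted alkene already in place.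

Step 15
Reactants: 21 the C31 terminal alkyne of step 14, 12 (3R,4S)-3,4-dihydroxy-2,6,6-trimethylcyclohex-1-en-1-yl trifluoromethanesulfonate
Product: 23 (3S,4R,3′R)-7,8,7′,8′-tetradehydro-β,β-carotene-3,4,3′-triol, via silyl ether 22 (not isolated)
Conditions: Pd(PPh3)4 (5 mol %), CuI (10 mol %), Et3N (3 equiv), THF/DMF, rt, Ar, dark; then Bu4NF (3 equiv), THF, 0 °C → rt, same flask
Reagents that add atoms: none
Why: Sonogashira coupling of the terminal alkyne with the unprotected diol triflate forms the C6–C7 bond without touching the three stereocentres, and fluoride then cleaves the silyl ether in the same flask, so no acid meets the acid-labile allylic 4-hydroxy polyene.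

**Compound list**

1 | 3-[(tert-butyldimethylsilyl)oxy]cyclobutan-1-one | O=C1CC(O[Si](C)(C)C(C)(C)C)C1 | starting material
2 | (4S)-4-[(tert-butyldimethylsilyl)oxy]-2,2-dimethylcyclopentan-1-one | O=C1C[C@@H](O[Si](C)(C)C(C)(C)C)CC1(C)C | intermediate
3 | (4R)-4-[(tert-butyldimethylsilyl)oxy]-2,2,6-trimethylcyclohexan-1-one (C6 epimer mixture) | O=C1C(C)C[C@@H](O[Si](C)(C)C(C)(C)C)CC1(C)C | intermediate
4 | (4R)-4-[(tert-butyldimethylsilyl)oxy]-2,6,6-trimethylcyclohex-1-en-1-yl trifluoromethanesulfonate | CC1=C(OS(=O)(=O)C(F)(F)F)C(C)(C)C[C@H](O[Si](C)(C)C(C)(C)C)C1 | intermediate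
5 | cyclopent-3-en-1-ol | OC1CC=CC1 | starting material
6 | cyclopentane-1,2,4-triol with cis-1,2-diol (C4 epimer mixture) | OC1C[C@@H](O)[C@@H](O)C1 | intermediate
7 | (3aR,6aS)-2,2-dimethyltetrahydro-4H-cyclopenta[d][1,3]dioxol-5-ol (C5 epimer mixture) | OC1C[C@H]2OC(C)(C)O[C@H]2C1 | intermediate
8 | (3aR,6aS)-2,2-dimethyltetrahydro-4H-cyclopenta[d][1,3]dioxol-5-one (meso; cis-3,4-(isopropylidenedioxy)cyclopentanone) | O=C1C[C@H]2OC(C)(C)O[C@H]2C1 | intermediate
9 | (4S,5R)-4,5-(isopropylidenedioxy)-2,2-dimethylcyclohexan-1-one [(3aR,7aS)-2,2,6,6-tetramethylhexahydro-1,3-benzodioxol-5-one] | O=C1C[C@H]2OC(C)(C)O[C@H]2CC1(C)C | intermediate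
10 | (4S,5R)-4,5-(isopropylidenedioxy)-2,2,6-trimethylcyclohexan-1-one (C6 epimer mixture) | O=C1C(C)[C@H]2OC(C)(C)O[C@H]2CC1(C)C | intermediate
11 | (3aR,7aS)-2,2,4,6,6-pentamethyl-3a,6,7,7a-tetrahydro-1,3-benzodioxol-5-yl trifluoromethanesulfonate (acetonide of 12) | CC1=C(OS(=O)(=O)C(F)(F)F)C(C)(C)C[C@@H]2OC(C)(C)O[C@H]12 | intermediate
12 | (3R,4S)-3,4-dihydroxy-2,6,6-trimethylcyclohex-1-en-1-yl trifluoromethanesulfonate | O=S(=O)(OC1=C(C)[C@@H](O)[C@@H](O)CC1(C)C)C(F)(F)F | intermediate
13 | fumaraldehyde bis(dimethyl acetal), (E)-1,1,4,4-tetramethoxybut-2-ene | COC(OC)/C=C/C(OC)OC | starting material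
14 | ethyl prop-1-enyl ether (E/Z mixture) | CC=COCC | starting material
15 | (E)-1,8-diethoxy-1,3,6,8-tetramethoxy-2,7-dimethyloct-4-ene (diastereomer mixture) | CCOC(OC)C(C)C(OC)/C=C/C(OC)C(C)C(OC)OCC | intermediate
16 | (2E,4E,6E)-2,7-dimethylocta-2,4,6-trienedial | O=C/C(C)=C/C=C/C=C(C)/C=O | intermediate
17 | (E)-3-methylpent-2-en-4-yn-1-ol | C#C/C(C)=C/CO | starting material
18 | [(2E)-3-methylpent-2-en-4-yn-1-yl]triphenylphosphonium bromide | C#C/C(C)=C/C[P+](c1ccccc1)(c1ccccc1)c1ccccc1.[Br-] | intermediate
19 | (2E,4E,6E,8E,10E)-2,7,11-trimethyltrideca-2,4,6,8,10-pentaen-12-ynal | C#C/C(C)=C/C=C/C(C)=C/C=C/C=C(C)/C=O | intermediate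
20 | (2E,4E,6E,8E,10E)-13-[(4R)-4-[(tert-butyldimethylsilyl)oxy]-2,6,6-trimethylcyclohex-1-en-1-yl]-2,7,11-trimethyltrideca-2,4,6,8,10-pentaen-12-ynal | CC1=C(C#C/C(C)=C/C=C/C(C)=C/C=C/C=C(C)/C=O)C(C)(C)C[C@H](O[Si](C)(C)C(C)(C)C)C1 | intermediate
21 | tert-butyldimethyl{[(1R)-3,5,5-trimethyl-4-[(3E,5E,7E,9E,11E,13E,15E)-3,7,12,16-tetramethyloctadeca-3,5,7,9,11,13,15-heptaene-1,17-diyn-1-yl]cyclohex-3-en-1-yl]oxy}silane | CC1=C(C#C/C(C)=C/C=C/C(C)=C/C=C/C=C(C)/C=C/C=C(\C)C#C)C(C)(C)C[C@H](O[Si](C)(C)C(C)(C)C)C1 | intermediate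
22 | 3′-O-(tert-butyldimethylsilyl) ether of 23 | CC1=C(C#C/C(C)=C/C=C/C(C)=C/C=C/C=C(C)/C=C/C=C(\C)C#CC2=C(C)[C@@H](O)[C@@H](O)CC2(C)C)C(C)(C)C[C@H](O[Si](C)(C)C(C)(C)C)C1 | intermediate
23 | (3S,4R,3′R)-7,8,7′,8′-tetradehydro-β,β-carotene-3,4,3′-triol (all-E) | CC1=C(C#C/C(C)=C/C=C/C(C)=C/C=C/C=C(C)/C=C/C=C(\C)C#CC2=C(C)[C@@H](O)[C@@H](O)CC2(C)C)C(C)(C)C[C@H](O)C1 | target

**Step count and risk**

Total step count: 15. Longest linear sequence: 7 (steps 4, 5, 6, 7, 8, 9, 15).

The three steps most likely to fail:

Step 6 (proposed new method; cyclopentanones are less reactive than cyclobutanones and the enantiotopic-group selection is unproven). The fallback uses known chemistry, sets out from 8 and comes back at 10. Ketone 8 is condensed with (S)-1-amino-2-(methoxymethyl)pyrrolidine to give the SAMP hydrazone of 8 F5. Deprotonation with LiN(i-Pr)2 (THF, 0 °C) and methylation with MeI at −100 °C gives the methylated SAMP hydrazone F6; the auxiliary selects one enantiotopic α-carbon and the methyl enters trans to the acetonide. Saturated aqueous oxalic acid/Et2O then releases (2R,3R,4S)-3,4-(isopropylidenedioxy)-2-methylcyclopentan-1-one F7 (RAMP is used instead if the opposite sense is found). Achiral AlMe3-promoted homologation of F7 with 2-diazopropane, in which the CH2 carbon rather than the CHMe carbon migrates, gives 10 directly. Here the desymmetrisation is done by auxiliary-controlled alkylation and the ring expansion only has to be regioselective.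

Step 1 (proposed new method; background racemic insertion and the sense and level of induction are unknown). The fallback uses known chemistry, sets out from 1 and comes back at 2. Isopropenylmagnesium bromide (THF, −78 °C) adds to 1 to give 3-[(tert-butyldimethylsilyl)oxy]-1-(prop-1-en-2-yl)cyclobutan-1-ol F1. TsOH·H2O (10 mol %) in CH2Cl2 triggers the classical protio-semipinacol ring expansion to racemic 4-[(tert-butyldimethylsilyl)oxy]-2,2-dimethylcyclopentan-1-one F2. Reagent-controlled reduction with (S)-2-methyl-CBS-oxazaborolidine/BH3·SMe2 converts the two enantiomers into separable diastereomers, (1R,4S)-4-[(tert-butyldimethylsilyl)oxy]-2,2-dimethylcyclopentan-1-ol F3 and (1R,4R)-4-[(tert-butyldimethylsilyl)oxy]-2,2-dimethylcyclopentan-1-ol F4. After chromatography F3 is oxidised with Dess–Martin periodinane to 2. The maximum yield is 50 % and the enantiomeric purity is set by the selectivity of the reduction.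

Step 8 (the tetrasubstituted enolate carries a β-alkoxy leaving group and may eliminate before it is triflated). The fallback sets out from 10 and comes back at 22. Hydrazine hydrate/Et3N in EtOH gives the hydrazone of 10 F8. I2 and tetramethylguanidine in Et2O/THF (Barton vinyl iodide synthesis, no enolate involved, only one β-hydrogen available) give (3aR,7aS)-5-iodo-2,2,4,6,6-pentamethyl-3a,6,7,7a-tetrahydro-1,3-benzodioxole F9. Aqueous TFA removes the acetonide to give (1S,2R)-4-iodo-3,5,5-trimethylcyclohex-3-ene-1,2-diol F10. F10 takes the place of 12 in the Sonogashira coupling of step 15 and so rejoins the route at 22.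

**Further compounds**

F1 | step 1 | 3-[(tert-butyldimethylsilyl)oxy]-1-(prop-1-en-2-yl)cyclobutan-1-ol (cis/trans mixture) | CC(=C)C1(O)CC(O[Si](C)(C)C(C)(C)C)C1
F2 | step 1 | racemic 4-[(tert-butyldimethylsilyl)oxy]-2,2-dimethylcyclopentan-1-one | O=C1CC(O[Si](C)(C)C(C)(C)C)CC1(C)C
F3 | step 1 | (1R,4S)-4-[(tert-butyldimethylsilyl)oxy]-2,2-dimethylcyclopentan-1-ol | O[C@@H]1C[C@@H](O[Si](C)(C)C(C)(C)C)CC1(C)C
F4 | step 1 | (1R,4R)-4-[(tert-butyldimethylsilyl)oxy]-2,2-dimethylcyclopentan-1-ol | O[C@@H]1C[C@H](O[Si](C)(C)C(C)(C)C)CC1(C)C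
F5 | step 6 | SAMP hydrazone of 8 | COC[C@@H]1CCCN1N=C1C[C@H]2OC(C)(C)O[C@H]2C1
F6 | step 6 | SAMP hydrazone of (2R,3R,4S)-3,4-(isopropylidenedioxy)-2-methylcyclopentan-1-one | COC[C@@H]1CCCN1N=C1[C@H](C)[C@H]2OC(C)(C)O[C@H]2C1
F7 | step 6 | (2R,3R,4S)-3,4-(isopropylidenedioxy)-2-methylcyclopentan-1-one | O=C1[C@H](C)[C@H]2OC(C)(C)O[C@H]2C1
F8 | step 8 | hydrazone of 10 | NN=C1C(C)[C@H]2OC(C)(C)O[C@H]2CC1(C)C
F9 | step 8 | (3aR,7aS)-5-iodo-2,2,4,6,6-pentamethyl-3a,6,7,7a-tetrahydro-1,3-benzodioxole | CC1=C(I)C(C)(C)C[C@@H]2OC(C)(C)O[C@H]12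
F10 | step 8 | (1S,2R)-4-iodo-3,5,5-trimethylcyclohex-3-ene-1,2-diol | IC1=C(C)[C@@H](O)[C@@H](O)CC1(C)C
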